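**Assumption:** Angustone B has no stereocenters. The gem-dimethyl carbon has two identical methyls and the prenyl alkene has two methyls on one carbon. "Single enantiomer" is therefore moot, and no step needs stereocontrol. The one carbinol stereocenter in the route (compound 10) is racemic and destroyed in the next step.

**Second assumption:** In Step 4 the chromone closes through the less hindered 6'-OH, which gives the 6-prenyl isomer. I expect about 3:1 selectivity; the minor 8-prenyl isomer is removed by chromatography.

## Retrosynthetic overview
1. Last step: remove two MOM groups from a protected 5-hydroxyisoflavone.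
2. Disconnect the isoflavone C3–C1' bond (Suzuki coupling) into an A-ring 3-iodochromone carrying the 6-prenyl group and a B-ring boronic acid that already contains the 2,2-dimethylchromene.
3. Order of ring formation:
   - A ring: MOM-protect phloroacetophenone, C-prenylate it, then form the pyranone (enaminone, then I2).
   - B ring: form the angular pyran from bis-MOM resorcinol by C2-lithiation, addition of prenal and acid cyclization. Lithiation between the two oxygens fixes the angular regiochemistry. MOM-directed ortho-borylation then puts boron at the carbon that becomes C1'.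
4. The two fragments join in the Suzuki coupling, followed by deprotection.

## Route

**Step 1**
Reactants: 1 (2,4,6-trihydroxyacetophenone)
Product: 2 (1-[2,6-dihydroxy-4-(methoxymethoxy)phenyl]ethanone)
Conditions: MOMCl (1.0 equiv), K2CO3, acetone, 0 °C → rt
Reagents that add atoms: MOMCl, ClCOC
Why: The 4-OH is the most acidic and is not chelated to the C=O, so it is selectively alkylated (Williamson-type MOM protection) while the two chelated ortho OH groups stay free.

**Step 2**
Reactants: 2; 3 (prenyl bromide, 1-bromo-3-methylbut-2-ene)
Product: 4 (1-[2,6-dihydroxy-4-(methoxymethoxy)-3-(3-methylbut-2-enyl)phenyl]ethanone)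
Conditions: 3 (1.0 equiv), KOH, MeOH/H2O, 0 °C → rt
Reagents that add atoms: none beyond reactant 3
Why: In protic solvent the phloroglucinol-type phenoxide is C-alkylated ortho to the oxygen (C-prenylation); C3 and C5 are equivalent, so only one mono-prenyl regioisomer forms. Yield is moderate, and O- and di-prenylated by-products are removed by chromatography.

**Step 3**
Reactants: 4
Product: 5 ((E)-3-(dimethylamino)-1-[2,6-dihydroxy-4-(methoxymethoxy)-3-prenylphenyl]prop-2-en-1-one)
Conditions: DMF-DMA, toluene, 90 °C
Reagents that add atoms: DMF-DMA, CN(C)C(OC)OC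
Why: The acetyl methyl group condenses with the DMF acetal to give the enaminone (enaminone formation). The chelated phenols are not methylated under these conditions.

**Step 4**
Reactants: 5
Product: 6 (3-iodo-5-hydroxy-7-(methoxymethoxy)-6-prenylchromone)
Conditions: I2 (1.2 equiv), CHCl3, 0 °C → rt
Reagents that add atoms: I2, II
Why: I2 iodinates the enaminone α-carbon. The ortho OH then attacks the β-carbon and Me2NH is lost (iodo-cyclization to the 3-iodochromone). The bulky enaminone chain sits on the side away from the prenyl group, so the 6'-OH, the one remote from the prenyl-bearing carbon, closes the ring and the prenyl ends up at C6.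

**Step 5**
Reactants: 7 (resorcinol)
Product: 8 (1,3-bis(methoxymethoxy)benzene)
Conditions: NaH (2.2 equiv), MOMCl (2.2 equiv), DMF/THF, 0 °C → rt
Reagents that add atoms: MOMCl, ClCOC
Why: Double Williamson-type MOM protection sets up a doubly directed ortho-metalation.

**Step 6**
Reactants: 8; 9 (3-methylbut-2-enal, prenal)
Product: 10 (1-[2,6-bis(methoxymethoxy)phenyl]-3-methylbut-2-en-1-ol, racemic)
Conditions: n-BuLi, THF, 0 °C, 2 h; then 9, –78 °C → rt
Reagents that add atoms: none beyond reactant 9
Why: Directed ortho-lithiation occurs only at C2, between the two OMOM groups, and the aryllithium adds 1,2 to the enal. This fixes the angular regiochemistry of the future pyran ring. The new carbinol stereocenter is racemic and is destroyed in Step 7.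

**Step 7**
Reactants: 10
Product: 11 (2,2-dimethyl-2H-chromen-5-ol)
Conditions: TsOH·H2O (0.3 equiv), MeOH, 60 °C
Reagents that add atoms: none
Why: Acid removes both MOM groups and ionizes the allylic/benzylic alcohol. The free ortho phenol traps the tertiary allyl cation terminus in a 6-endo closure to the 2,2-dimethyl-2H-chromene (acid-mediated chromene formation).

**Step 8**
Reactants: 11
Product: 12 (5-(methoxymethoxy)-2,2-dimethyl-2H-chromene)
Conditions: MOMCl, iPr2NEt, CH2Cl2, 0 °C → rt
Reagents that add atoms: MOMCl, ClCOC
Why: This re-protects the phenol as a strong directing group for the next step (MOM protection).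

**Step 9**
Reactants: 12
Product: 13 ((5-(methoxymethoxy)-2,2-dimethyl-2H-chromen-6-yl)boronic acid)
Conditions: n-BuLi, THF, 0 °C, 2 h; then B(OiPr)3, –78 °C → rt; aq. NH4Cl work-up
Reagents that add atoms: triisopropyl borate, CC(C)OB(OC(C)C)OC(C)C
Why: The OMOM group directs lithiation to its only free ortho position, C6, which becomes C1' of the isoflavone. Borate trapping then gives the boronic acid (directed ortho-metalation/borylation).

**Step 10**
Reactants: 6; 13
Product: 14 (5-hydroxy-7-(methoxymethoxy)-6-prenyl-3-[2'-(methoxymethoxy)-3',4'-(2,2-dimethylpyrano)phenyl]chromen-4-one)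
Conditions: Pd(PPh3)4 (5 mol %), Na2CO3 (aq), DME, 80 °C
Reagents that add atoms: none
Why: Suzuki–Miyaura coupling joins the vinyl iodide-type C3–I bond to the aryl boronic acid and builds the isoflavone C3–C1' bond. The prenyl group, both MOM groups, the chromene and the chelated 5-OH are untouched by Pd(0)/carbonate.

**Step 11**
Reactants: 14
Product: 15 (Angustone B)
Conditions: TsOH·H2O (2 equiv), MeOH/CH2Cl2 1:1, 40 °C
Reagents that add atoms: none
Why: Mild acid transacetalization removes both aryl MOM ethers (MOM deprotection). The chromene, prenyl alkene and chelated 5-OH survive, and no stereocenter is involved.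

## Compound list
1 | 2,4,6-trihydroxyacetophenone | CC(=O)c1c(O)cc(O)cc1O | starting material
2 | 1-[2,6-dihydroxy-4-(methoxymethoxy)phenyl]ethanone | CC(=O)c1c(O)cc(OCOC)cc1O | intermediate
3 | prenyl bromide | CC(C)=CCBr | starting material
4 | 1-[2,6-dihydroxy-4-(methoxymethoxy)-3-prenylphenyl]ethanone | CC(=O)c1c(O)c(CC=C(C)C)c(OCOC)cc1O | intermediate
5 | (E)-enaminone | CN(C)/C=C/C(=O)c1c(O)c(CC=C(C)C)c(OCOC)cc1O | intermediate
6 | 3-iodo-5-hydroxy-7-MOMO-6-prenylchromone | CC(C)=CCc1c(OCOC)cc2occ(I)c(=O)c2c1O | intermediate
7 | resorcinol | Oc1cccc(O)c1 | starting material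
8 | 1,3-bis(methoxymethoxy)benzene | COCOc1cccc(OCOC)c1 | intermediate
9 | 3-methylbut-2-enal (prenal) | CC(C)=CC=O | starting material
10 | 1-[2,6-bis(MOMO)phenyl]-3-methylbut-2-en-1-ol (racemic) | COCOc1cccc(OCOC)c1C(O)C=C(C)C | intermediate
11 | 2,2-dimethyl-2H-chromen-5-ol | CC1(C)C=Cc2c(O)cccc2O1 | intermediate
12 | 5-MOMO-2,2-dimethyl-2H-chromene | CC1(C)C=Cc2c(OCOC)cccc2O1 | intermediate
13 | (5-MOMO-2,2-dimethyl-2H-chromen-6-yl)boronic acid | B(O)(O)c1ccc2OC(C)(C)C=Cc2c1OCOC | intermediate
14 | bis-MOM-protected Angustone B | CC(C)=CCc1c(OCOC)cc2occ(-c3ccc4c(c3OCOC)C=CC(C)(C)O4)c(=O)c2c1O | intermediate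
15 | Angustone B (achiral) | CC(C)=CCc1c(O)cc2occ(-c3ccc4c(c3O)C=CC(C)(C)O4)c(=O)c2c1O | target

**Total steps:** 11.
**Longest linear sequence:** 7 steps (resorcinol → 8 → 10 → 11 → 12 → 13 → 14 → 15).

## Three steps most likely to fail
1. **Step 4 (regioselective closure; prenyl alkene vs I2).** The 8-prenyl isomer may form, or the prenyl group may iodocyclize with the ortho phenol.
   - Fallback: change the route so the ring closure is forced. Lithiate 1,3,5-tris(MOMO)benzene and prenylate it at C2, lithiate C4 and acylate, selectively cleave only the unhindered ortho MOM with MgBr2, then run the enaminone/iodination sequence.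
2. **Step 7 (acid cyclization to the 5-hydroxychromene).** The cation may be trapped by MeOH, or the material may dimerize or polymerize.
   - Fallback: build 11 by a different route. Condense 1,3-cyclohexanedione with prenal (Knoevenagel/6π-oxa-electrocyclization) to the tetrahydrochromenone, then aromatize with Pd/C or I2/MeOH.
3. **Step 11 (final MOM removal).** Acid may open the chromene or cyclize the 5-OH/6-prenyl unit.
   - Fallback: use SEM instead of MOM on the 7-O and 2'-O positions from the start (SEM is also a directing group), and remove both in the last step with TBAF or MgBr2 under non-protic-acid conditions.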